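**Plan**

- The target is oxacyclotritriacontan-2-one, a 33-membered lactone with no other functional group; ring carbons are numbered C1 (carbonyl) to C32 (the CH2 on the ring oxygen).
- Retrosynthesis: the four methylenes C10–C13 are redrawn as a conjugated diyne C10≡C11–C12≡C13. Its central ring bond C11–C12 is then cut to two terminal alkynes, whose acetylide carbons have the same (nucleophilic) polarity and are joined oxidatively. Next the ester C1–O bond is cut. Last, the C21 alkynol is traced back through triple-bond migration to a propargylic C–C cut.
- Enabling feature: C11–C12 sits in an unbranched polymethylene stretch, flanked by the unsubstituted CH2 groups C10 and C13. A linear diyne can therefore stand in for C10–C13 and be erased by hydrogenation, and the 33-membered ring is large enough to hold this rigid rod without strain.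
- Forward: C11 + C10 chain union by dianion alkylation, zipper migration of the triple bond to the chain end, esterification with undec-10-ynoic acid, closure of the only ring by Eglinton coupling, saturation.
- Stereochemistry: none to set; the target has no stereocenter and no double bond.

Key step: step 4

Remark: the target is taken as the achiral lactone of 32-hydroxydotriacontanoic acid (C32H62O2); undec-10-yn-1-ol, 1-bromodecane and undec-10-ynoic acid are taken as commercial.

**Route**

Step 1
Reactants: 1 undec-10-yn-1-ol; 2 1-bromodecane
Product: 5 henicos-10-yn-1-ol, via dilithium salt of undec-10-yn-1-ol 3 (not isolated), via lithium henicos-10-yn-1-olate 4 (not isolated)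
Conditions: n-BuLi (2.1 equiv), THF/HMPA, −78 to 0 °C; then 2, 0 °C to rt; H2O quench
Reagents that add atoms: none
Why: Alkylation of an alkynol dianion, in which the acetylide carbon displaces the primary bromide by SN2 much faster than the aggregated lithium alkoxide oxygen does, so no protecting group is needed and no stereocenter is formed.

Step 2
Reactants: 5 henicos-10-yn-1-ol
Product: 7 henicos-20-yn-1-ol, via dipotassium salt of henicos-20-yn-1-ol 6 (not isolated)
Conditions: KH (5 equiv), H2N(CH2)3NH2, rt; then 5 in THF, 0 °C to rt; H2O quench
Reagents that add atoms: none
Why: Alkyne zipper reaction, in which potassium 3-aminopropylamide walks the triple bond along the chain by reversible propargyl–allenyl proton shifts until the terminal potassium acetylide forms irreversibly at the methyl end, the only terminus open because the other end carries the alkoxide.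

Step 3
Reactants: 7 henicos-20-yn-1-ol; 8 undec-10-ynoic acid
Product: 9 henicos-20-yn-1-yl undec-10-ynoate
Conditions: DCC (1.1 equiv), DMAP (0.1 equiv), CH2Cl2, 0 °C to rt
Reagents that add atoms: none
Why: Steglich esterification, in which the carbodiimide activates the acid and DMAP relays the acyl group to the unhindered primary alcohol; both terminal alkynes are inert under these conditions.

Step 4
Reactants: 9 henicos-20-yn-1-yl undec-10-ynoate
Product: 11 oxacyclotritriaconta-11,13-diyn-2-one, via dicopper bis-acetylide 10 (not isolated)
Conditions: Cu(OAc)2 (10 equiv), pyridine/MeCN (3:1), 60 °C, syringe-pump addition of 9 over 24 h (final ca. 1 mM), N2, dark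
Reagents that add atoms: none
Why: Eglinton oxidative alkyne coupling: each terminal alkyne, acidified by π-coordination to copper, is deprotonated by pyridine to a copper acetylide (10), and the two acetylide carbons, both nucleophilic, are joined inside a dinuclear copper assembly while each divalent copper takes up one electron and leaves as monovalent CuOAc. The closest known reaction type is the high-dilution Glaser–Eglinton macrocyclisation of α,ω-diynes, long used for large carbocycles and macrolide rings. The only ring, the 33-membered lactone, closes end to end between the two chain termini, both reacting carbons being digonal and both triple bonds becoming endocyclic, and the 29-atom tether between C10 and C13 spans the rigid four-carbon rod without strain. No stereocenter is formed. The selectivity needed is ring closure over intermolecular coupling to cyclic dimer and oligomers, which slow addition into excess Cu(OAc)2 secures by keeping the stationary concentration of free alkyne termini very low; chemoselectivity is no issue because the ester and the saturated chain are inert to divalent copper in pyridine.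

Step 5
Reactants: 11 oxacyclotritriaconta-11,13-diyn-2-one
Product: 12 oxacyclotritriacontan-2-one
Conditions: H2 (1 atm), 10% Pd/C, EtOAc/THF, rt
Reagents that add atoms: none
Why: Exhaustive heterogeneous hydrogenation saturates both triple bonds of the conjugated diyne (four equivalents of H2) and leaves the lactone untouched, since no C–O bond is allylic, propargylic or benzylic.

**Compound list**

1 | undec-10-yn-1-ol | OCCCCCCCCCC#C | starting material
2 | 1-bromodecane | CCCCCCCCCCBr | starting material
3 | dilithium salt of undec-10-yn-1-ol (lithium alkoxide and lithium acetylide) | [Li+].[Li+].[O-]CCCCCCCCCC#[C-] | intermediate (not isolated)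
4 | lithium henicos-10-yn-1-olate | [Li+].[O-]CCCCCCCCCC#CCCCCCCCCCC | intermediate (not isolated)
5 | henicos-10-yn-1-ol | OCCCCCCCCCC#CCCCCCCCCCC | intermediate
6 | dipotassium salt of henicos-20-yn-1-ol (potassium alkoxide and terminal potassium acetylide) | [K+].[K+].[O-]CCCCCCCCCCCCCCCCCCCC#[C-] | intermediate (not isolated)
7 | henicos-20-yn-1-ol | OCCCCCCCCCCCCCCCCCCCC#C | intermediate
8 | undec-10-ynoic acid | OC(=O)CCCCCCCCC#C | starting material
9 | henicos-20-yn-1-yl undec-10-ynoate | C#CCCCCCCCCC(=O)OCCCCCCCCCCCCCCCCCCCC#C | intermediate
10 | dicopper bis-acetylide of ester 9 (each terminal alkyne carbon bound to CuOAc; drawn without pyridine ligands) | CC(=O)O[Cu]C#CCCCCCCCCC(=O)OCCCCCCCCCCCCCCCCCCCC#C[Cu]OC(C)=O | intermediate (not isolated)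
11 | oxacyclotritriaconta-11,13-diyn-2-one (33-membered lactone with a conjugated diyne at ring positions 11–14) | O=C1CCCCCCCCC#CC#CCCCCCCCCCCCCCCCCCCCO1 | intermediate
12 | oxacyclotritriacontan-2-one (lactone of 32-hydroxydotriacontanoic acid; achiral) | O=C1CCCCCCCCCCCCCCCCCCCCCCCCCCCCCCCO1 | target

**Totals**

Total step count: 5. Longest linear sequence: 5 steps (1 → 5 → 7 → 9 → 11 → 12).

**Steps most likely to fail**

1. Step 4 (Eglinton macrocyclisation). Intermolecular oxidative coupling may outrun ring closure, so that chain growth and cyclodimerisation consume the diyne ester. The fallback separates formation of the diyne bond from ring closure. It sets out from 7 and 8. Bromination of the terminal alkyne of 7 (NBS, AgNO3 cat., acetone, rt) should give 21-bromohenicos-20-yn-1-ol F1. Cadiot–Chodkiewicz cross-coupling of F1 with the terminal alkyne of 8 (CuCl cat., NH2OH·HCl, aqueous EtNH2, MeOH/THF, 0 °C to rt) should give 32-hydroxydotriaconta-10,12-diynoic acid F2. Yamaguchi macrolactonisation of F2 (2,4,6-trichlorobenzoyl chloride, Et3N, THF; then slow addition to DMAP in toluene, reflux, high dilution) then closes the ring at the ester C–O bond, and the fallback comes back to the route at 11.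

2. Step 2 (alkyne zipper). Migration over ten positions may stall, for instance through poor solubility of the long-chain potassium alkoxide in the diamine or partial quenching of the amide base, leaving positional alkyne isomers that cannot be separated. The fallback installs the terminal alkyne directly and leaves an internal triple bond in the chain, which the final hydrogenation removes anyway. It sets out from 1. The dianion of 1 (n-BuLi, 2.1 equiv, THF/HMPA) is alkylated with excess 1,8-dibromooctane (BrCCCCCCCCBr) to give 19-bromononadec-10-yn-1-ol F3. Displacement of the bromide with lithium acetylide–ethylenediamine complex (excess, DMSO, 0 °C to rt) should give henicosa-10,20-diyn-1-ol F4. Steglich esterification with 8 (DCC, DMAP, CH2Cl2) gives henicosa-10,20-diyn-1-yl undec-10-ynoate F5. Eglinton coupling under the conditions of step 4 engages only the two terminal alkynes and should give oxacyclotritriaconta-11,13,23-triyn-2-one F6. Hydrogenation (H2, 10% Pd/C, EtOAc/THF) saturates all three triple bonds, and the fallback comes back to the route at 12.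

3. Step 1 (dianion alkylation). O-alkylation by the lithium alkoxide and base-induced elimination of the bromide may compete with C-alkylation, or dianion formation may be incomplete. The fallback removes the competing oxygen nucleophile. It sets out from 1. Protection with 3,4-dihydro-2H-pyran (PPTS cat., CH2Cl2, rt) gives 2-(undec-10-yn-1-yloxy)oxane F7. Lithiation (n-BuLi, THF/HMPA, −78 °C) and alkylation with 2 give 2-(henicos-10-yn-1-yloxy)oxane F8. Acetal exchange (PPTS, MeOH, 50 °C) frees the alcohol, and the fallback comes back to the route at 5.

**Further compounds**

F1 | step 4 | 21-bromohenicos-20-yn-1-ol | OCCCCCCCCCCCCCCCCCCCC#CBr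
F2 | step 4 | 32-hydroxydotriaconta-10,12-diynoic acid | OC(=O)CCCCCCCCC#CC#CCCCCCCCCCCCCCCCCCCCO
F3 | step 2 | 19-bromononadec-10-yn-1-ol | OCCCCCCCCCC#CCCCCCCCCBr
F4 | step 2 | henicosa-10,20-diyn-1-ol | OCCCCCCCCCC#CCCCCCCCCC#C
F5 | step 2 | henicosa-10,20-diyn-1-yl undec-10-ynoate | C#CCCCCCCCCC(=O)OCCCCCCCCCC#CCCCCCCCCC#C
F6 | step 2 | oxacyclotritriaconta-11,13,23-triyn-2-one | O=C1CCCCCCCCC#CC#CCCCCCCCCC#CCCCCCCCCCO1
F7 | step 1 | 2-(undec-10-yn-1-yloxy)oxane (racemic at the acetal carbon) | C#CCCCCCCCCCOC1CCCCO1
F8 | step 1 | 2-(henicos-10-yn-1-yloxy)oxane (racemic at the acetal carbon) | CCCCCCCCCCC#CCCCCCCCCCOC1CCCCO1
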